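The readings come from a simulation for substances that don't exist; scatter was added.

I started from the feed.

| setting | violet | green | Thursday's | Monday's | Sunday's | Saturday's |
|---|---|---|---|---|---|---|
| starting material | 0.050 M | 0.050 M | 0.050 M | 0.10 M | 0.20 M | 0.40 M |
| coupling partner | 0.0525 M (fed, over 30 h) | 0.10 M (fed, over 30 h) | 0.0525 M (fed, over 30 h) | 0.0525 M (fed, over 30 h) | 0.0525 M (fed, over 30 h) | 0.0525 M (fed, over 30 h) |
| initiator | 10 mM | 7 mM | 7.0 mM | 7.0 mM | 7.0 mM | 7.0 mM |
| remark | run made earlier | run made earlier |  |  |  |  |
| time |  |  | 50 h | 50 h | 50 h | 50 h |

| run | time / h | target / % | starting material / % |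
|---|---|---|---|
| violet | 0.833 | 0.2 | 99.4 |
| violet | 2.50 | 1.7 | 97.5 |
| violet | 5.00 | 0.8 | 96.7 |
| violet | 8.00 | 4.5 | 92.7 |
| violet | 10.0 | 7.2 | 88.2 |
| green | 0.833 | 0 | 100.7 |
| green | 1.50 | 0 | 99.0 |
| green | 3.00 | 2.1 | 97.1 |
| green | 5.00 | 3.2 | 94.6 |
| green | 10.0 | 7.6 | 88.4 |

(each reading ± 1 percentage point)

- percent here means starting material units held: one ended chains A counts as two
- the analysis behind the earlier runs scatters by 1 percentage point, standard deviation
- what may be going on: initiator -> 2 initiating radical; starting material + initiating radical -> capped initiator + first chain carrier; coupling partner + first chain carrier -> target + second chain carrier; starting material + second chain carrier -> released group + first chain carrier; 2 first chain carrier -> ended chains A; 2 second chain carrier -> ended chains B; 2 coupling partner -> self-condensation product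
- "hardly changes" means that all values lie within two and a half points (for a concentration: within two and a half percent of the largest)

1. amount of target at the end, in percent of the starting material charged for Thursday's, Monday's, Sunday's, Saturday's, in this order
2. the shape of the row from first to last (rises, then falls / falls, then rises / falls all the way / hardly changes / rises all the way)

Target is the thing to follow, so I turned percent into concentration. Carriers were never read, and I took them as steady, the fastest rung. Next I asked which chain step was slow. The target readings could not answer that, for they are few and scatter by 1 percentage point. So I made it an assumption, not a finding: the partner step as the rate-limiting step, with first chain carrier as resting state, and the making of target as pseudo-first-order in [coupling partner].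

That gave me the capture constant, the first-order constant at which the chain turns coupling partner into target, 0.0344 h⁻¹, read from violet against the partner dosed and scaled to 7.0 mM of initiator by a square root, my assumption. It holds no [starting material]. The next rung was partner's life on the chain, 20.1 h, shorter than the dose of 30 h.

Green warned me: on twice violet's dose it held 3.80 mM of target against 3.60 mM, so I put no figure on the millimolar amount. With dose and initiator held, I committed to the same [target] in all four flasks, so each doubling of the charge gives half the percent, and Thursday's stands above Saturday's by a factor 8.00.

The forecast gave 32 %, 27 %, 16 % and 8 %, shape falls all the way, holding that “Absolute target therefore rises”, from 16.0 mM to 32.0 mM; its factor is 4.00.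

    initiator → 2 initiating radical (k = 0.0140 h⁻¹)
    starting material + initiating radical → capped initiator + first chain carrier (k = 67000 M⁻¹ s⁻¹)
    coupling partner + first chain carrier → target + second chain carrier (k = 2.60 × 10⁶ M⁻¹ h⁻¹)
    starting material + second chain carrier → released group + first chain carrier (k = 51000 M⁻¹ s⁻¹)
    2 first chain carrier → ended chains A (k = 9.00 × 10⁷ M⁻¹ s⁻¹)
    2 second chain carrier → ended chains B (k = 5.40 × 10⁷ M⁻¹ s⁻¹)
    2 coupling partner → self-condensation product (k = 6.60 M⁻¹ h⁻¹)

The flask gave 26.5 %, 13.3 %, 6.63 % and 3.32 %, falls all the way, a factor of 7.98: Thursday's held 13.3 mM of target and Saturday's 13.3 mM. At the capture constant, Thursday's amount asks for a mean [coupling partner] of 7.70 mM over 50 h, and Saturday's for 7.72 mM. On Thursday's flask at 20.3 h, self-condensation used 3.4 times the partner that coupling used. At 50.0 h that ratio was 0.73.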